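**Retrosynthetic overview**

- The strategy rests on the benzene ring of the target, which carries the CH2 of the (R)-2-hydroxyheptadecyl chain at ring C1, the free OH at ring C3 and the OMe at ring C5. This is a tetraketide-type 5-alkylresorcinol; a temporary carboxyl at ring C2, tied to O3 as an acetonide, distinguishes O3 from O5.
- Target ⇐ desilylation, loss of the ring C2 carboxyl and O5-methylation of a 5-alkyl-7-hydroxy-benzodioxinone (resorcylate acetonide).
- Resorcylate acetonide ⇐ base-mediated aldol cycloaromatisation of a 6-(2,4-dioxoalkyl)dioxinone. This forms the ring C1–C2 bond and the benzene ring, the only ring made in the route.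
- Diketo-dioxinone ⇐ C-acylation of the dianion of 6-(2-oxopropyl)dioxinone with the Weinreb amide of (R)-3-silyloxyoctadecanoic acid.
- The (R)-carbinol ⇐ RuCl2[(R)-BINAP] hydrogenation of methyl 3-oxooctadecanoate, made from palmitoyl chloride and Meldrum's acid.

Key step: step 7

Assumption: the SMILES descriptor corresponds to the (R)-carbinol (OH > CH2Ar > CH2-alkyl > H). The priority order is unchanged when the arylmethyl arm is an acylmethyl arm, so methyl (R)-3-hydroxyoctadecanoate maps directly onto the target.

**Route**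

Step 1
Reactants: 1 palmitoyl chloride; 2 Meldrum's acid
Product: 4 methyl 3-oxooctadecanoate, via acyl Meldrum's acid 3 (not isolated)
Conditions: pyridine, CH2Cl2, 0 °C → rt; then MeOH, reflux
Reagents that add atoms: methanol, CO
Why: C-acylation of Meldrum's acid followed by methanolysis of the acyl Meldrum's acid with loss of acetone and CO2 is the standard Meldrum's acid route to β-keto esters.

Step 2
Reactants: 4 methyl 3-oxooctadecanoate
Product: 5 methyl (R)-3-hydroxyoctadecanoate
Conditions: H2 (50 atm), RuCl2[(R)-BINAP] (0.5 mol%), MeOH/CH2Cl2, 50 °C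
Reagents that add atoms: none
Why: Noyori asymmetric hydrogenation, in which the β-keto ester chelates ruthenium through both carbonyls and the (R)-BINAP ligand directs hydride to the ketone face that gives the (R)-carbinol, as is general for 3-oxoalkanoates.

Step 3
Reactants: 5 methyl (R)-3-hydroxyoctadecanoate
Product: 6 methyl (R)-3-(tert-butyldimethylsilyloxy)octadecanoate
Conditions: TBSCl, imidazole, DMF, rt
Reagents that add atoms: tert-butyldimethylsilyl chloride, CC(C)(C)[Si](C)(C)Cl
Why: Imidazole-promoted silylation of a secondary alcohol is a standard silyl ether formation that leaves the ester and the stereocentre untouched.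

Step 4
Reactants: 6 methyl (R)-3-(tert-butyldimethylsilyloxy)octadecanoate
Product: 7 (R)-3-(tert-butyldimethylsilyloxy)-N-methoxy-N-methyloctadecanamide
Conditions: MeNHOMe·HCl, iPrMgCl, THF, −20 → 0 °C
Reagents that add atoms: N,O-dimethylhydroxylamine hydrochloride, CNOC.Cl
Why: The chloromagnesium amide of N,O-dimethylhydroxylamine converts the ester into the Weinreb amide by addition–elimination at low temperature, conditions that tolerate β-silyloxy esters.

Step 5
Reactants: 8 2,2,6-trimethyl-4H-1,3-dioxin-4-one
Product: 10 2,2-dimethyl-6-(2-oxopropyl)-4H-1,3-dioxin-4-one, via lithium dienolate 9 (not isolated)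
Conditions: LiN(SiMe3)2 (1 equiv per 8), THF, −78 °C; then AcCl (0.5 equiv), −78 °C; aq. NH4Cl
Reagents that add atoms: acetyl chloride, CC(Cl)=O
Why: γ-Deprotonation gives the extended lithium dienolate, which is C-acylated at its γ-carbon by acetyl chloride (vinylogous Claisen acylation), the second equivalent of dienolate taking up the acidic proton of the product.

Step 6
Reactants: 10 2,2-dimethyl-6-(2-oxopropyl)-4H-1,3-dioxin-4-one; 7 (R)-3-(tert-butyldimethylsilyloxy)-N-methoxy-N-methyloctadecanamide
Product: 12 6-[(6R)-6-(tert-butyldimethylsilyloxy)-2,4-dioxohenicosyl]-2,2-dimethyl-4H-1,3-dioxin-4-one, via dilithium dianion 11 (not isolated)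
Conditions: LiN(iPr)2 (2.2 equiv per 10), THF, −78 °C; then 7, −78 → −40 °C; aq. NH4Cl; crude 12 taken on directly
Reagents that add atoms: none
Why: Claisen-type C-acylation at the terminal, last-formed and most nucleophilic carbon of the keto-dioxinone dianion by the N-methoxy-N-methylamide, an acyl donor that does not over-react, while the stereocentre β to the amide carbonyl is not enolisable.

Step 7
Reactants: 12 6-[(6R)-6-(tert-butyldimethylsilyloxy)-2,4-dioxohenicosyl]-2,2-dimethyl-4H-1,3-dioxin-4-one
Product: 14 5-[(2R)-2-(tert-butyldimethylsilyloxy)heptadecyl]-7-hydroxy-2,2-dimethyl-4H-benzo[d][1,3]dioxin-4-one, via cyclic aldol adduct 13 (not isolated)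
Conditions: Et3N, CH2Cl2, rt
Reagents that add atoms: none
Why: Et3N removes a proton from the side-chain C1' methylene (flanked by the dioxinone and the C2' ketone), and the resulting vinylogous enolate attacks through the dioxinone α-carbon (dioxinone C5) at the distal C4' ketone to give aldol 13; E1cB loss of water and enolisation of the C2' ketone then give the phenol, with aromaticity as the driving force. The closest known reaction type is the amine-mediated aldol cycloaromatisation of 6-(2,4-dioxoalkyl)dioxinones to resorcylate acetonides, the laboratory counterpart of tetraketide cyclisation by polyketide synthases. The single ring closed, the benzene ring, forms in a 6-(enolendo)-exo-trig mode: the enol-ether C=C of the dioxinone lies inside the new ring and the C4' carbonyl oxygen outside it, and the new bond is ring C1–C2 of the target (C5–C4a of the benzodioxinone). No new stereocentre persists, since the carbinol carbon of 13 is lost on dehydration, and the (R)-silyloxy centre is not α to a carbonyl and keeps its configuration. The step needs C–C closure to win over O-cyclisation to a pyranone and over β-elimination of the silyloxy group: at room temperature the dioxinone keeps the carboxyl masked so no acylketene is available, the mild base is taken up by the much more acidic C1'/C3' positions and not by C5', and the silanolate is a poor leaving group. Because the carboxyl and its ortho oxygen are tied in the acetonide, the only free phenol of 14 is the one para to the carbonyl, the oxygen that must become OMe.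

Step 8
Reactants: 14 5-[(2R)-2-(tert-butyldimethylsilyloxy)heptadecyl]-7-hydroxy-2,2-dimethyl-4H-benzo[d][1,3]dioxin-4-one
Product: 15 5-[(2R)-2-(tert-butyldimethylsilyloxy)heptadecyl]-7-methoxy-2,2-dimethyl-4H-benzo[d][1,3]dioxin-4-one
Conditions: MeI, K2CO3, acetone, rt
Reagents that add atoms: iodomethane, CI
Why: Williamson ether synthesis on the only free phenol, which is acidic (para to the lactone carbonyl), while the other ring oxygen is locked in the acetonide and the silyl ether is inert to K2CO3.

Step 9
Reactants: 15 5-[(2R)-2-(tert-butyldimethylsilyloxy)heptadecyl]-7-methoxy-2,2-dimethyl-4H-benzo[d][1,3]dioxin-4-one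
Product: 17 3-[(2R)-2-(tert-butyldimethylsilyloxy)heptadecyl]-5-methoxyphenol, via salicylic acid 16 (not isolated)
Conditions: KOH, MeOH/H2O, 120 °C (sealed tube); then 1 M HCl to pH 4
Reagents that add atoms: none
Why: Hydroxide opens the benzodioxinone with release of acetone, and the resulting 2-hydroxy-4-methoxybenzoate, whose carboxyl-bearing carbon is ortho and para to oxygen, should undergo ipso-protonation and thermal loss of CO2 (decarboxylative saponification of a β-resorcylate); any silyl ether lost here is already the target and is carried through step 10.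

Step 10
Reactants: 17 3-[(2R)-2-(tert-butyldimethylsilyloxy)heptadecyl]-5-methoxyphenol
Product: 18 3-[(2R)-2-hydroxyheptadecyl]-5-methoxyphenol (CNP0573802.1)
Conditions: Bu4NF, THF, rt; aqueous work-up
Reagents that add atoms: none
Why: Fluoride-induced cleavage of the silyl ether, driven by the Si–F bond, breaks only the O–Si bond, so the (R)-configuration at the carbinol carbon is retained.

**Compound list**

1 | palmitoyl chloride | CCCCCCCCCCCCCCCC(Cl)=O | starting material
2 | Meldrum's acid (2,2-dimethyl-1,3-dioxane-4,6-dione) | CC1(C)OC(=O)CC(=O)O1 | starting material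
3 | 5-(1-hydroxyhexadecylidene)-2,2-dimethyl-1,3-dioxane-4,6-dione (acyl Meldrum's acid, enol form) | CCCCCCCCCCCCCCCC(O)=C1C(=O)OC(C)(C)OC1=O | intermediate
4 | methyl 3-oxooctadecanoate | CCCCCCCCCCCCCCCC(=O)CC(=O)OC | intermediate
5 | methyl (R)-3-hydroxyoctadecanoate | CCCCCCCCCCCCCCC[C@@H](O)CC(=O)OC | intermediate
6 | methyl (R)-3-(tert-butyldimethylsilyloxy)octadecanoate | CCCCCCCCCCCCCCC[C@@H](O[Si](C)(C)C(C)(C)C)CC(=O)OC | intermediate
7 | (R)-3-(tert-butyldimethylsilyloxy)-N-methoxy-N-methyloctadecanamide | CCCCCCCCCCCCCCC[C@@H](O[Si](C)(C)C(C)(C)C)CC(=O)N(C)OC | intermediate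
8 | 2,2,6-trimethyl-4H-1,3-dioxin-4-one | CC1=CC(=O)OC(C)(C)O1 | starting material
9 | lithium dienolate of 8 (lithium 2,2-dimethyl-6-methylene-6H-1,3-dioxin-4-olate) | C=C1C=C(O[Li])OC(C)(C)O1 | intermediate
10 | 2,2-dimethyl-6-(2-oxopropyl)-4H-1,3-dioxin-4-one | CC(=O)CC1=CC(=O)OC(C)(C)O1 | intermediate
11 | dilithium dianion of 10 (bis-enolate, drawn as one resonance form) | C=C(O[Li])C=C1C=C(O[Li])OC(C)(C)O1 | intermediate
12 | 6-[(6R)-6-(tert-butyldimethylsilyloxy)-2,4-dioxohenicosyl]-2,2-dimethyl-4H-1,3-dioxin-4-one (drawn as the triketo tautomer) | CCCCCCCCCCCCCCC[C@@H](O[Si](C)(C)C(C)(C)C)CC(=O)CC(=O)CC1=CC(=O)OC(C)(C)O1 | intermediate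
13 | 5-[(2R)-2-(tert-butyldimethylsilyloxy)heptadecyl]-5-hydroxy-2,2-dimethyl-5,6-dihydro-4H-benzo[d][1,3]dioxine-4,7(8H)-dione (both C5 epimers) | CCCCCCCCCCCCCCC[C@@H](O[Si](C)(C)C(C)(C)C)CC1(O)CC(=O)CC2=C1C(=O)OC(C)(C)O2 | intermediate
14 | 5-[(2R)-2-(tert-butyldimethylsilyloxy)heptadecyl]-7-hydroxy-2,2-dimethyl-4H-benzo[d][1,3]dioxin-4-one | CCCCCCCCCCCCCCC[C@@H](O[Si](C)(C)C(C)(C)C)Cc1cc(O)cc2OC(C)(C)OC(=O)c12 | intermediate
15 | 5-[(2R)-2-(tert-butyldimethylsilyloxy)heptadecyl]-7-methoxy-2,2-dimethyl-4H-benzo[d][1,3]dioxin-4-one | CCCCCCCCCCCCCCC[C@@H](O[Si](C)(C)C(C)(C)C)Cc1cc(OC)cc2OC(C)(C)OC(=O)c12 | intermediate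
16 | 2-[(2R)-2-(tert-butyldimethylsilyloxy)heptadecyl]-6-hydroxy-4-methoxybenzoic acid (present as its potassium salt) | CCCCCCCCCCCCCCC[C@@H](O[Si](C)(C)C(C)(C)C)Cc1cc(OC)cc(O)c1C(=O)O | intermediate
17 | 3-[(2R)-2-(tert-butyldimethylsilyloxy)heptadecyl]-5-methoxyphenol | CCCCCCCCCCCCCCC[C@@H](O[Si](C)(C)C(C)(C)C)Cc1cc(O)cc(OC)c1 | intermediate
18 | 3-[(2R)-2-hydroxyheptadecyl]-5-methoxyphenol | CCCCCCCCCCCCCCC[C@@H](O)Cc1cc(O)cc(OC)c1 | target

**Step count**

Total: 10 steps. Longest linear sequence: 9 steps (steps 1–4 and 6–10, from palmitoyl chloride); step 5 is a one-step side branch from 8.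

**Steps most likely to fail, with fallbacks**

Step 7. The chain may enolise toward C5' and expel the silanolate, or the closure may stall at the aldol stage without dehydration. The fallback sets out from 12 and comes back at 17.
- Heating 12 with MeOH in toluene (110 °C, sealed tube) should release acetone by retro-[4+2] fragmentation to give the acylketene (R)-9-(tert-butyldimethylsilyloxy)-3,5,7-trioxotetracos-1-en-1-one F1.
- Methanol traps F1 as methyl (R)-9-(tert-butyldimethylsilyloxy)-3,5,7-trioxotetracosanoate F2, whose C2 is now a doubly activated β-keto ester carbon and a better aldol donor than the dioxinone carbon.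
- Cs2CO3 in MeOH at 0 °C, then AcOH, should close and dehydrate F2 to methyl 2-[(2R)-2-(tert-butyldimethylsilyloxy)heptadecyl]-4,6-dihydroxybenzoate F3.
- MeI (1 equiv) with K2CO3 in acetone should methylate only the hydroxyl para to the ester, the ortho hydroxyl being hydrogen-bonded to the ester carbonyl, to give methyl 2-[(2R)-2-(tert-butyldimethylsilyloxy)heptadecyl]-6-hydroxy-4-methoxybenzoate F4.
- Saponification of F4 under the conditions of step 9 passes through 16 to 17.

Step 6. The strongly basic dianion may take a proton from the α-methylene of the amide, with ensuing loss of silanolate, instead of undergoing acyl transfer, or acylation may occur on oxygen. The fallback sets out from 6 and 10 and comes back at 12.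
- Reduction of 6 with iBu2AlH (CH2Cl2, −78 °C) gives (R)-3-(tert-butyldimethylsilyloxy)octadecanal F5.
- Aldol addition of dianion 11 (from 10, LiN(iPr)2, THF, −78 °C) to the far more electrophilic aldehyde gives 6-[(6R)-6-(tert-butyldimethylsilyloxy)-4-hydroxy-2-oxohenicosyl]-2,2-dimethyl-4H-1,3-dioxin-4-one F6 as a mixture of carbinol epimers, which is of no consequence.
- Oxidation of F6 with Dess–Martin periodinane (NaHCO3, CH2Cl2, 0 °C) gives 12.

Step 9. Loss of CO2 from the electron-rich carboxylate may be incomplete in basic medium, since only one ortho oxygen activates the ipso carbon. The fallback sets out from 15 and comes back at 17.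
- Hydrolysis with LiOH (THF/H2O, 40 °C) and careful acidification allow the acid 16 to be isolated.
- Silver-catalysed protodecarboxylation of 16 (Ag2CO3 10 mol%, AcOH 5 mol%, DMSO, 120 °C), a known method for ortho-substituted benzoic acids that proceeds by a different mechanism from thermal ipso-protonation, should then give 17.

**Further compounds**

F1 | step 7 | (R)-9-(tert-butyldimethylsilyloxy)-3,5,7-trioxotetracos-1-en-1-one (acylketene) | CCCCCCCCCCCCCCC[C@@H](O[Si](C)(C)C(C)(C)C)CC(=O)CC(=O)CC(=O)C=C=O
F2 | step 7 | methyl (R)-9-(tert-butyldimethylsilyloxy)-3,5,7-trioxotetracosanoate | CCCCCCCCCCCCCCC[C@@H](O[Si](C)(C)C(C)(C)C)CC(=O)CC(=O)CC(=O)CC(=O)OC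
F3 | step 7 | methyl 2-[(2R)-2-(tert-butyldimethylsilyloxy)heptadecyl]-4,6-dihydroxybenzoate | CCCCCCCCCCCCCCC[C@@H](O[Si](C)(C)C(C)(C)C)Cc1cc(O)cc(O)c1C(=O)OC
F4 | step 7 | methyl 2-[(2R)-2-(tert-butyldimethylsilyloxy)heptadecyl]-6-hydroxy-4-methoxybenzoate | CCCCCCCCCCCCCCC[C@@H](O[Si](C)(C)C(C)(C)C)Cc1cc(OC)cc(O)c1C(=O)OC
F5 | step 6 | (R)-3-(tert-butyldimethylsilyloxy)octadecanal | CCCCCCCCCCCCCCC[C@@H](O[Si](C)(C)C(C)(C)C)CC=O
F6 | step 6 | 6-[(6R)-6-(tert-butyldimethylsilyloxy)-4-hydroxy-2-oxohenicosyl]-2,2-dimethyl-4H-1,3-dioxin-4-one | CCCCCCCCCCCCCCC[C@@H](O[Si](C)(C)C(C)(C)C)CC(O)CC(=O)CC1=CC(=O)OC(C)(C)O1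
F0 | step 9 | none | none
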